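## Analysis of the target

The target 21 is a bicyclo[3.3.1]nonane-2,4,9-trione of the polyprenylated acylphloroglucinol family. Ring A (C1–C2–C3–C4–C5–C9) is an enolised β-triketone that carries the 3-hydroxybenzoyl group on C3, and ring B (C1–C8–C7–C6–C5–C9) shares both bridgeheads and the C9 ketone with it. There are four stereocentres: C1 and C5 are prenylated quaternary bridgeheads tied to each other by the bicycle; C8 is quaternary (methyl and 4-methylpent-3-enyl, "homoprenyl") and bonded directly to C1; C7 is tertiary, with its prenyl on the ring A side of ring B (endo), cis to the homoprenyl and trans to the methyl on C8. In the tautomer drawn this is the (1S,5S,7S,8S) isomer. Four trisubstituted alkenes exclude hydrogenation, strong acid and free electrophilic halogen or oxidants; the enolised trione is acidic and closes onto the neighbouring prenyl under acid; the phenol is a second acidic site. The hard points are the bond between the quaternary carbons C1 and C8, the bridgehead C5, a C7 configuration that cannot be corrected by epimerisation, and an absolute configuration with no nearby functional group to steer a catalyst. The strategy rests on the C5–C6 bond: C5 is the prenyl-bearing enol carbon between C4 and C9, and C6 is the CH2 terminus of a 1,1-disubstituted alkene at C7, so both are nucleophilic; turning C5 into a bromide lets it react as a radical that closes ring B onto C6. Once that bond is opened, ring A with C9 is a dearomatised acylphloroglucinol, so every oxygen and the aroyl group can come from an aromatic precursor.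

## Retrosynthetic reasoning

**21 from 20 (O–S bond of a protecting group).** The last step only frees the phenol. An aryl sulfonate is used instead of an acetal: the group has to pass a Lewis-acid acylation, cold aqueous alkali, heating, electrophilic bromine and silyl radicals, and it leaves under hydroxide, where the trione is a delocalised enolate and the prenyl groups are untouched. An acetal could not be carried through the acylation and would need acid at the end, which closes the C4 enol onto the C5 prenyl.

**20 from 19 (C5–C6 and C7–H).** Cutting C5–C6 opens ring B at its least hindered bond and leaves a monocyclic dearomatised trione with the side chain C8–C7(=C6H2) on C1. Forward, the C5 radical must add to the CH2 terminus (6-endo), and the tertiary C7 radical must take hydrogen on the face turned away from the C2–C3–C4 bridge. C5 needs no separate control, because the bond can only form on the ring face that carries the chain. Cutting C1–C8 here instead would ask a radical or an enolate to join two quaternary carbons.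

**19 from 18 (C5–Br).** The bromine is placed by electrophilic attack on the enol carbon C5. This is the polarity reversal: the carbon that is nucleophilic in 18 becomes a radical precursor in 19. Both C5 epimers are acceptable, since they give the same planar radical.

**18 from 17, and 17 from 16 (C1–C8).** The bond between the two quaternary carbons is made by a [3,3] shift from the oxygen on C9 of aryl allyl ether 16 to the prenylated ortho carbon. A concerted intramolecular step is the most reliable way to join two fully substituted carbons. The ring cannot rearomatise and settles as the enolised trione. Because the ether oxygen lies between two equivalent prenylated carbons, there is no regiochemical choice. The relative configuration C1/C8 follows from the alkene geometry: through the chair transition state the Z ether (homoprenyl cis to the CH2O carbon) gives the arrangement of 21. The ether oxygen has no flanking carbonyl for two-point binding of a chiral Lewis acid, and Lewis acids would favour ionisation of the allylic C–O bond, so absolute configuration is not entrusted to a catalyst. The racemate 17, the first chiral compound of the route, is resolved to 18.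

**16 from 15 and 9 (O–C6).** The ether is formed at the most acidic hydroxyl of 15, the one para to the ketone, with the primary allylic alcohol 9 under redox-condensation conditions. No allylic halide has to be made, and C-alkylation, which would attach the chain through the wrong carbon, is avoided.

**15 from 14 and 2; 14 from 11 and 12 (via 13); 11 from 10.** The two ring prenyls are introduced by C-alkylation of the acylphloroglucinol 14 in water, and the ketone by Friedel–Crafts acylation of 12 with the acid chloride 13 of the sulfonate-protected acid 11, itself made from 10. This order puts the symmetric, fully oxygenated core together in three steps.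

**9 from 8; 8 from 5 and 6 (via 7); 5 from 3 (via 4); 3 from 1 and 2.** The tetrasubstituted alkene of 9 is the only stereo-element of this fragment. It is cut at the bond between the alkene carbon and the homoprenyl group: a Z enol triflate 5 of the prenylated keto ester 3 is formed under chelation control and coupled with retention with the organozinc 7 from 6. Reduction of ester 8 gives 9. Cutting at the alkene itself (olefination) would give no control over the geometry of a tetrasubstituted alkene.

## Alternatives that were turned down

**Alternative 1:** Photochemical acyl migration. The disconnection is C4–C5 of ring A, traced back to the acyl–oxygen bond of a bicyclic enol lactone A1: ring B with a C5=C9 double bond, the lactone oxygen on C9, the acyl carbon C4, a methoxy group on C2. On irradiation the O–C4 bond would break and the acyl and oxa-allyl radicals would recombine at C5 (1,3-acyl shift), giving the methyl enol ether A2 of the 2,4,9-trione.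
- For: the hindered bridgehead bond forms inside a solvent cage without reagents, and C5 is fixed by the existing ring. Ring B with its stereocentres could be built by enolate chemistry for which catalytic asymmetric methods exist, so on absolute control this plan is stronger than a resolution.
- Against: the key step solves none of the stereochemical problems (C1–C8, C7, C8), all of which must be settled beforehand on a cyclohexane. The radical pair can also lose CO or recombine at oxygen. Four alkenes sit near an excited carbonyl (oxetane formation, allylic hydrogen abstraction). A2 has no aroyl group, so C3 metalation and acylation, enol ether cleavage and phenol deprotection follow, at least three further steps.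
- Comparison: the chosen strategy takes ring A complete, with the aroyl group and all oxygens, from 12 and closes ring B in a single bond-forming step. It pays for this with a resolution.

**Alternative 2:** Gold-catalysed closure of ring A. The disconnection is C1–C2. A silyl enol ether A3 (C9=C1 enol ether of a cyclohexanone that carries the ynone C4(=O)–C3≡C2H on C5) would attack the alkyne terminus, activated by a cationic gold phosphine catalyst, in the 6-endo-dig mode and give the bicyclic enone A4.
- For: the reaction is catalytic, is of a type that forges bridgehead quaternary carbons in this ring system, and leaves the C9 ketone in place. The cyclohexanone precursor is open to catalytic asymmetric synthesis, which is again stronger than a resolution.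
- Against: the bond formed, C1–C2, starts from a tetrasubstituted enol ether carbon that is neighbour to the quaternary C8, the most crowded site of the molecule. Four electron-rich alkenes compete with the enol ether for the activated alkyne. A4 has C2 at the alkene oxidation level and no aroyl group, so C2 oxygenation, C3 acylation and deprotection add several steps to an already long linear synthesis of A3.
- Comparison: the chosen strategy makes the most hindered bond by a sigmatropic shift and leaves the ring-closing step only an unhindered CH2, and the oxidation pattern is present from the first aromatic intermediate.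

**Alternative 3:** Alkylation–Michael annulation. Both bonds of ring B (C5–C6 and C1–C8) are cut. The phenolate of the diprenyl acylphloroglucinol A5 would be C-alkylated at C5 by the allylic bromide of enal A6, and the resulting dienolate would add through C1 to the β-carbon of the enal, giving the C7 aldehyde A7.
- For: two C–C bonds and ring B form in one flask from an aromatic precursor closely related to 15, and phase-transfer versions of this annulation type can be made enantioselective. In bond economy and in absolute control this plan is stronger than the chosen one.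
- Against: (a) C7 is α to an aldehyde and the Michael step is reversible, so the formyl group should settle in the equatorial, exo position, whereas 21 needs the endo arrangement. (b) The acceptor carbon is β,β-disubstituted with two groups of similar size, and the enal geometry can scramble through the dienolate, so C8 relative to C1 is uncertain. (c) Turning the formyl group into a prenyl needs three or four steps on a free trione. (d) The acetal must be removed with acid at the end.
- Comparison: the chosen strategy fixes C8 through alkene geometry in a concerted step, sets C7 kinetically at a centre that cannot epimerise, and carries the C7 prenyl from the start. Its price is a resolution and a two-step ring closure (bromination, then radical).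

Key step: step 12

## Route

Remark: locants C1 to C9 are those of the bicyclic core of 21 and are kept for all intermediates; stereodescriptors of enolised compounds refer to the tautomer written in the SMILES.

Step 1
Reactants: 1 ethyl acetoacetate; 2 prenyl bromide (1-bromo-3-methylbut-2-ene)
Product: 3 ethyl 2-acetyl-5-methylhex-4-enoate
Conditions: K2CO3, acetone, reflux (1 in slight excess)
Reagents that add atoms: none
Why: Acetoacetic ester alkylation: the stabilised enolate is C-alkylated by the allylic bromide, and a slight excess of 1 keeps dialkylation low.

Step 2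
Reactants: 3 ethyl 2-acetyl-5-methylhex-4-enoate
Product: 5 ethyl (2Z)-2-(3-methylbut-2-en-1-yl)-3-(trifluoromethanesulfonyloxy)but-2-enoate, via sodium Z-enolate 4 (not isolated)
Conditions: NaH, Et2O, 0 °C; then Tf2O, −78 → 0 °C
Reagents that add atoms: trifluoromethanesulfonic anhydride, O=S(=O)(OS(=O)(=O)C(F)(F)F)C(F)(F)F
Why: Enol triflate formation from a β-keto ester: in a weakly coordinating solvent Na+ is chelated between the enolate and ester oxygens, so O-sulfonylation should give the isomer with OTf cis to the ester (Z).

Step 3
Reactants: 5 ethyl (2Z)-2-(3-methylbut-2-en-1-yl)-3-(trifluoromethanesulfonyloxy)but-2-enoate; 6 5-bromo-2-methylpent-2-ene (homoprenyl bromide)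
Product: 8 ethyl (2Z)-3,7-dimethyl-2-(3-methylbut-2-en-1-yl)octa-2,6-dienoate, via (4-methylpent-3-en-1-yl)zinc bromide 7 (not isolated)
Conditions: 6, Zn dust, LiCl, THF, 40 °C; then 5, Pd(dppf)Cl2 (3 mol%), THF, 50 °C
Reagents that add atoms: none
Why: Negishi coupling: zinc inserts into the primary bromide, and palladium-catalysed coupling with the enol triflate runs with retention at the alkene carbon, which should place homoprenyl cis and methyl trans to the ester; the wide bite angle of dppf favours reductive elimination over β-hydride elimination.

Step 4
Reactants: 8 ethyl (2Z)-3,7-dimethyl-2-(3-methylbut-2-en-1-yl)octa-2,6-dienoate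
Product: 9 (2Z)-3,7-dimethyl-2-(3-methylbut-2-en-1-yl)octa-2,6-dien-1-ol
Conditions: i-Bu2AlH (2.5 equiv), CH2Cl2, −78 → 0 °C; aq. Rochelle salt
Reagents that add atoms: none
Why: 1,2-Reduction of the α,β-unsaturated ester to the allylic alcohol; the geometry of the tetrasubstituted alkene is not touched.

Step 5
Reactants: 10 3-hydroxybenzoic acid
Product: 11 3-[(4-methylbenzenesulfonyl)oxy]benzoic acid
Conditions: TsCl (1.2 equiv), NaOH (aq, 3 equiv), THF, 0 °C → rt; then HCl (aq)
Reagents that add atoms: 4-methylbenzenesulfonyl chloride, Cc1ccc(cc1)S(Cl)(=O)=O
Why: Schotten–Baumann sulfonylation of the phenolate; any mixed carboxylic–sulfonic anhydride is hydrolysed in the aqueous base, so the free acid is recovered on acidification.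

Step 6
Reactants: 11 3-[(4-methylbenzenesulfonyl)oxy]benzoic acid; 12 phloroglucinol (benzene-1,3,5-triol)
Product: 14 3-(2,4,6-trihydroxybenzoyl)phenyl 4-methylbenzenesulfonate, via 3-(tosyloxy)benzoyl chloride 13 (not isolated)
Conditions: (COCl)2, DMF (cat.), CH2Cl2, rt, evaporate; then 12 (1.5 equiv), AlCl3, PhNO2, 0 → 60 °C; aq. HCl
Reagents that add atoms: none
Why: Acid chloride formation followed by Friedel–Crafts C-acylation of the triol, the standard entry to 2-acylphloroglucinols; the aryl sulfonate is inert to AlCl3 at this temperature, and a second acylation is slowed by the deactivating ketone and the excess of 12.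

Step 7
Reactants: 14 3-(2,4,6-trihydroxybenzoyl)phenyl 4-methylbenzenesulfonate; 2 prenyl bromide
Product: 15 3-[2,4,6-trihydroxy-3,5-bis(3-methylbut-2-en-1-yl)benzoyl]phenyl 4-methylbenzenesulfonate
Conditions: 2 (2.1 equiv), KOH (5% aq), 0 °C; then HCl (aq)
Reagents that add atoms: none
Why: C-Alkylation of an acylphloroglucinolate: in water the oxygen atoms are solvated and the anion reacts through carbon, so the two prenyl groups should enter the two free ring positions; at 0 °C the aryl sulfonate is not hydrolysed.

Step 8
Reactants: 15 3-[2,4,6-trihydroxy-3,5-bis(3-methylbut-2-en-1-yl)benzoyl]phenyl 4-methylbenzenesulfonate; 9 (2Z)-3,7-dimethyl-2-(3-methylbut-2-en-1-yl)octa-2,6-dien-1-ol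
Product: 16 3-[4-{[(2Z)-3,7-dimethyl-2-(3-methylbut-2-en-1-yl)octa-2,6-dien-1-yl]oxy}-2,6-dihydroxy-3,5-bis(3-methylbut-2-en-1-yl)benzoyl]phenyl 4-methylbenzenesulfonate
Conditions: PPh3, DIAD, THF, 0 °C → rt
Reagents that add atoms: none
Why: Mitsunobu etherification: the hydroxyl para to the ketone is the most acidic and is not hydrogen-bonded to the carbonyl, so it should be the one alkylated, and the primary allylic oxyphosphonium ion is displaced by SN2 without allylic shift. An ether formed at an ortho oxygen could still deliver the chain to the same prenylated carbon in step 9.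

Step 9
Reactants: 16 the Z allyl aryl ether
Product: 17 racemic 3-{[2,4-dihydroxy-3,5-bis(3-methylbut-2-en-1-yl)-6-oxo-5-(2,6,10-trimethyl-7-methylideneundeca-2,9-dien-6-yl)cyclohexa-1,3-dien-1-yl]carbonyl}phenyl 4-methylbenzenesulfonate (pair 5S,6'S and 5R,6'R; ring carbon 5 is C1 and chain carbon 6' is C8)
Conditions: PhNEt2, 140 °C, Ar
Reagents that add atoms: none
Why: Aromatic Claisen rearrangement onto a substituted ortho carbon: the O–C6 bond breaks, C8 bonds to the prenylated carbon C1, and the dienone, unable to rearomatise, tautomerises to the enolised trione. The two ortho carbons are equivalent; the chair transition state keeps C7 and its prenyl away from the ring and with the Z ether should join C1 and C8 in the relative configuration of 21, as a racemate. The basic solvent suppresses acid-promoted ionisation of the allylic ether.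

Step 10
Reactants: 17 the racemic trione
Product: 18 3-({(5S)-2,4-dihydroxy-3,5-bis(3-methylbut-2-en-1-yl)-6-oxo-5-[(6S)-2,6,10-trimethyl-7-methylideneundeca-2,9-dien-6-yl]cyclohexa-1,3-dien-1-yl}carbonyl)phenyl 4-methylbenzenesulfonate (C1 and C8 as in 21)
Conditions: preparative HPLC, cellulose tris(3,5-dimethylphenylcarbamate) on silica, hexane/i-PrOH/CF3CO2H (0.1%), rt
Reagents that add atoms: none
Why: Resolution by chromatography on a chiral stationary phase at the first chiral compound of the route; the acid modifier keeps the enol tautomers in fast exchange. The fraction to be carried on is assigned by anomalous-dispersion X-ray analysis of a crystalline bromide or sulfonate derived from it, or by correlation with 21.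

Step 11
Reactants: 18 the (1S,8S) trione
Product: 19 3-{[3-bromo-2-hydroxy-3,5-bis(3-methylbut-2-en-1-yl)-4,6-dioxo-5-(2,6,10-trimethyl-7-methylideneundeca-2,9-dien-6-yl)cyclohex-1-en-1-yl]carbonyl}phenyl 4-methylbenzenesulfonate (C1 and C8 as in 18; both epimers at the brominated carbon C5)
Conditions: NBS (1.05 equiv), CH2Cl2, −78 °C, dark; used without chromatography
Reagents that add atoms: N-bromosuccinimide, BrN1C(=O)CCC1=O
Why: Electrophilic α-bromination of a 2-alkyl-1,3-dione unit: C5 is the only alkyl-bearing enol carbon and at −78 °C is far more nucleophilic than the isolated alkenes or the acyl-bearing C3. Both C5 epimers should form, and both give the same radical in step 12.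

Step 12
Reactants: 19 the C5 bromide
Product: 20 (1S,5S,7S,8S)-4-hydroxy-8-methyl-1,5,7-tris(3-methylbut-2-en-1-yl)-8-(4-methylpent-3-en-1-yl)-3-{3-[(4-methylbenzenesulfonyl)oxy]benzoyl}bicyclo[3.3.1]non-3-ene-2,9-dione
Conditions: (Me3Si)3SiH (1.3 equiv, syringe pump over 4 h), Et3B (0.3 equiv), air, PhMe (0.005 M), 0 °C → rt
Reagents that add atoms: none
Why: Ethyl radicals from Et3B and O2 start a silyl radical chain, and (Me3Si)3Si• abstracts bromine from C5 to give a radical delocalised over C9=O and the C4=C3–C2=O unit, which is electrophilic and polarity-matched to the electron-rich 1,1-disubstituted alkene. It adds to the unsubstituted terminus C6 and closes ring B in the 6-endo-trig mode, the mode preferred by 2-oxohex-5-enyl radicals when the inner alkene carbon is substituted and the ketone (here C9) lies inside the forming ring. The closest known reaction type is the reductive radical cyclisation of 2-halo-1,3-dicarbonyl compounds onto alkenes. The C5–C6 bond can only form on the face of the trione ring that carries the C8 chain, so C5 follows from C1 and its prenyl ends up equatorial on ring B. The tertiary C7 radical cannot reach the prenyls on C1 and C5, which are locked equatorial, and should be quenched by the bulky silane on the convex face, away from the C2–C3–C4 bridge; this sets C7 with the prenyl endo and cis to the C8 homoprenyl. The step needs chemoselectivity for C6 over 5-exo attack on the C1 prenyl, over reaction through C3 and over early reduction of the C5 radical. The unhindered CH2 terminus, the tertiary product radical, the gem-disubstitution at C8, retention of the chelated acyl-enol unit only on reaction through C5, and slow addition of the silane at high dilution are expected to secure it.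

Step 13
Reactants: 20 the bicyclic aryl sulfonate
Product: 21 (1S,5S,7S,8S)-4-hydroxy-3-(3-hydroxybenzoyl)-8-methyl-1,5,7-tris(3-methylbut-2-en-1-yl)-8-(4-methylpent-3-en-1-yl)bicyclo[3.3.1]non-3-ene-2,9-dione
Conditions: LiOH (6 equiv), 1,4-dioxane/H2O, 70 °C; then aq. citric acid to pH 3
Reagents that add atoms: none
Why: Sulfonate ester hydrolysis: hydroxide attacks sulfur and the phenolate leaves. The trione is a delocalised enolate under these conditions and should resist retro-Claisen cleavage, no acid meets the prenyl groups, and the absence of an alcohol solvent avoids an alkyl sulfonate that could alkylate the product.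

## Compound list

1 | ethyl acetoacetate | CCOC(=O)CC(C)=O | starting material
2 | prenyl bromide (1-bromo-3-methylbut-2-ene) | CC(C)=CCBr | starting material
3 | ethyl 2-acetyl-5-methylhex-4-enoate (racemic) | CCOC(=O)C(CC=C(C)C)C(C)=O | intermediate
4 | sodium (2Z)-enolate of 3 (not isolated) | CCOC(=O)/C(CC=C(C)C)=C(/C)[O-].[Na+] | intermediate
5 | ethyl (2Z)-2-(3-methylbut-2-en-1-yl)-3-(trifluoromethanesulfonyloxy)but-2-enoate | CCOC(=O)/C(CC=C(C)C)=C(/C)OS(=O)(=O)C(F)(F)F | intermediate
6 | 5-bromo-2-methylpent-2-ene (homoprenyl bromide) | CC(C)=CCCBr | starting material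
7 | (4-methylpent-3-en-1-yl)zinc bromide (not isolated) | CC(C)=CCC[Zn]Br | intermediate
8 | ethyl (2Z)-3,7-dimethyl-2-(3-methylbut-2-en-1-yl)octa-2,6-dienoate | CCOC(=O)/C(CC=C(C)C)=C(/C)CCC=C(C)C | intermediate
9 | (2Z)-3,7-dimethyl-2-(3-methylbut-2-en-1-yl)octa-2,6-dien-1-ol | OC/C(CC=C(C)C)=C(/C)CCC=C(C)C | intermediate
10 | 3-hydroxybenzoic acid | OC(=O)c1cccc(O)c1 | starting material
11 | 3-[(4-methylbenzenesulfonyl)oxy]benzoic acid | Cc1ccc(cc1)S(=O)(=O)Oc1cccc(c1)C(O)=O | intermediate
12 | phloroglucinol (benzene-1,3,5-triol) | Oc1cc(O)cc(O)c1 | starting material
13 | 3-[(4-methylbenzenesulfonyl)oxy]benzoyl chloride (not isolated) | Cc1ccc(cc1)S(=O)(=O)Oc1cccc(c1)C(Cl)=O | intermediate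
14 | 3-(2,4,6-trihydroxybenzoyl)phenyl 4-methylbenzenesulfonate | Cc1ccc(cc1)S(=O)(=O)Oc1cccc(c1)C(=O)c1c(O)cc(O)cc1O | intermediate
15 | 3-[2,4,6-trihydroxy-3,5-bis(3-methylbut-2-en-1-yl)benzoyl]phenyl 4-methylbenzenesulfonate | Cc1ccc(cc1)S(=O)(=O)Oc1cccc(c1)C(=O)c1c(O)c(CC=C(C)C)c(O)c(CC=C(C)C)c1O | intermediate
16 | 3-[4-{[(2Z)-3,7-dimethyl-2-(3-methylbut-2-en-1-yl)octa-2,6-dien-1-yl]oxy}-2,6-dihydroxy-3,5-bis(3-methylbut-2-en-1-yl)benzoyl]phenyl 4-methylbenzenesulfonate | Cc1ccc(cc1)S(=O)(=O)Oc1cccc(c1)C(=O)c1c(O)c(CC=C(C)C)c(OC/C(CC=C(C)C)=C(/C)CCC=C(C)C)c(CC=C(C)C)c1O | intermediate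
17 | racemic 3-{[2,4-dihydroxy-3,5-bis(3-methylbut-2-en-1-yl)-6-oxo-5-(2,6,10-trimethyl-7-methylideneundeca-2,9-dien-6-yl)cyclohexa-1,3-dien-1-yl]carbonyl}phenyl 4-methylbenzenesulfonate, 1:1 mixture of the (5S,6'S) and (5R,6'R) enantiomers | CC(C)=CCC[C@@](C)(C(=C)CC=C(C)C)[C@]1(CC=C(C)C)C(=O)C(C(=O)c2cccc(OS(=O)(=O)c3ccc(C)cc3)c2)=C(O)C(CC=C(C)C)=C1O.CC(C)=CCC[C@](C)(C(=C)CC=C(C)C)[C@@]1(CC=C(C)C)C(=O)C(C(=O)c2cccc(OS(=O)(=O)c3ccc(C)cc3)c2)=C(O)C(CC=C(C)C)=C1O | intermediate
18 | 3-({(5S)-2,4-dihydroxy-3,5-bis(3-methylbut-2-en-1-yl)-6-oxo-5-[(6S)-2,6,10-trimethyl-7-methylideneundeca-2,9-dien-6-yl]cyclohexa-1,3-dien-1-yl}carbonyl)phenyl 4-methylbenzenesulfonate | CC(C)=CCC[C@@](C)(C(=C)CC=C(C)C)[C@]1(CC=C(C)C)C(=O)C(C(=O)c2cccc(OS(=O)(=O)c3ccc(C)cc3)c2)=C(O)C(CC=C(C)C)=C1O | intermediate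
19 | 3-{[3-bromo-2-hydroxy-3,5-bis(3-methylbut-2-en-1-yl)-4,6-dioxo-5-(2,6,10-trimethyl-7-methylideneundeca-2,9-dien-6-yl)cyclohex-1-en-1-yl]carbonyl}phenyl 4-methylbenzenesulfonate, C1 and C8 as in 18, both C5 epimers | CC(C)=CCC[C@@](C)(C(=C)CC=C(C)C)[C@]1(CC=C(C)C)C(=O)C(C(=O)c2cccc(OS(=O)(=O)c3ccc(C)cc3)c2)=C(O)C(Br)(CC=C(C)C)C1=O | intermediate
20 | (1S,5S,7S,8S)-4-hydroxy-8-methyl-1,5,7-tris(3-methylbut-2-en-1-yl)-8-(4-methylpent-3-en-1-yl)-3-{3-[(4-methylbenzenesulfonyl)oxy]benzoyl}bicyclo[3.3.1]non-3-ene-2,9-dione | CC(C)=CCC[C@@]1(C)[C@@H](CC=C(C)C)C[C@]2(CC=C(C)C)C(=O)[C@@]1(CC=C(C)C)C(=O)C(C(=O)c1cccc(OS(=O)(=O)c3ccc(C)cc3)c1)=C2O | intermediate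
21 | (1S,5S,7S,8S)-4-hydroxy-3-(3-hydroxybenzoyl)-8-methyl-1,5,7-tris(3-methylbut-2-en-1-yl)-8-(4-methylpent-3-en-1-yl)bicyclo[3.3.1]non-3-ene-2,9-dione | CC(C)=CCC[C@@]1(C)[C@@H](CC=C(C)C)C[C@]2(CC=C(C)C)C(=O)[C@@]1(CC=C(C)C)C(=O)C(C(=O)c1cccc(O)c1)=C2O | target

## Step count and weak points

Total: 13 steps. Longest linear sequence: 10 steps (1 → 3 → 5 → 8 → 9 → 16 → 17 → 18 → 19 → 20 → 21); the aromatic branch from 10 needs 3 steps to reach 15.

**Step 12 (key step).** Three things can go wrong:
- The stabilised, electrophilic C5 radical may be reduced early by the hydridic Si–H bond before it cyclises. This returns 18, which can be brominated again.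
- Ring closure may go 5-exo onto the prenyl on C1, which sits on the other face of the nearly planar trione ring.
- Hydrogen delivery at C7 may not discriminate enough between the faces, because the exo face is flanked by the axial methyl on C8.

The acidic enol may also consume Et3B by protonolysis; an azo initiator active near 30 °C can then replace it.

Fallback, from 19 back to 20: separate bond formation from hydrogen transfer. A bromine-atom-transfer cyclisation without any hydride (CuBr with tris(2-pyridylmethyl)amine in CH2Cl2, or Et3B and air alone) lets the slow, possibly reversible addition run to the more stable bicyclo[3.3.1] radical, which is trapped as the tertiary C7 bromide F1. F1 is then reduced with (Me3Si)3SiH under radical initiation; the same C7 radical is formed and takes hydrogen on the exo face to give 20.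

**Step 9.** The most likely failure is loss of diastereocontrol through a competing boat transition state, since both ortho positions and both alkene termini are fully substituted. Heterolysis of the allylic C–O bond, which would give products of a formal 1,3-shift, is the second risk. Fallback, from 3 back to 17: if the rearrangement runs mainly through the boat, the geometric isomer is used.
- Triflation of 3 under non-chelating conditions (Tf2O, aq. Me4NOH, hexane) gives ethyl (2E)-2-(3-methylbut-2-en-1-yl)-3-(trifluoromethanesulfonyloxy)but-2-enoate F2.
- Negishi coupling with 7 gives ethyl (2E)-3,7-dimethyl-2-(3-methylbut-2-en-1-yl)octa-2,6-dienoate F3.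
- Reduction with i-Bu2AlH gives (2E)-3,7-dimethyl-2-(3-methylbut-2-en-1-yl)octa-2,6-dien-1-ol F4.
- Mitsunobu reaction with 15 gives the E aryl allyl ether F5, whose boat transition state leads to the same relative configuration, that is to 17.

**Step 11.** The 2-bromo-1,3-dione is itself a donor of electrophilic bromine, so transfer of bromine to the alkenes (bromo-etherification with the enol), bromination of the aryl rings, and loss of bromine on silica are the likely problems. Fallback, from 18 directly to 20: the C5 radical is generated oxidatively from the enol with Mn(OAc)3·2H2O in degassed ethanol. No halide is isolated, the radical closes ring B as in step 12, and the tertiary C7 radical, which this oxidant does not oxidise readily, takes hydrogen from the solvent. This fallback makes no new compound.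

**Step 8.** The phenol is ambident and carries three hydroxyl groups, so etherification at an ortho oxygen, C-alkylation, or allylic transposition in the oxyphosphonium ion can lower the return. Fallback, from 9 back to 16: the alcohol is converted with PPh3 and CBr4 at −40 °C into (2Z)-1-bromo-3,7-dimethyl-2-(3-methylbut-2-en-1-yl)octa-2,6-diene F6, and 15 is alkylated with F6 and K2CO3 in acetone at 0 °C. In a dipolar aprotic medium the potassium phenolate of the para hydroxyl reacts through oxygen and gives 16.

## Further compounds

F1 | step 12 | (1S,5S,8R)-7-bromo-4-hydroxy-8-methyl-1,5,7-tris(3-methylbut-2-en-1-yl)-8-(4-methylpent-3-en-1-yl)-3-{3-[(4-methylbenzenesulfonyl)oxy]benzoyl}bicyclo[3.3.1]non-3-ene-2,9-dione (C7 unassigned) | CC(C)=CCC[C@@]1(C)C(Br)(CC=C(C)C)C[C@]2(CC=C(C)C)C(=O)[C@@]1(CC=C(C)C)C(=O)C(C(=O)c1cccc(OS(=O)(=O)c3ccc(C)cc3)c1)=C2O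
F2 | step 9 | ethyl (2E)-2-(3-methylbut-2-en-1-yl)-3-(trifluoromethanesulfonyloxy)but-2-enoate | CCOC(=O)/C(CC=C(C)C)=C(\C)OS(=O)(=O)C(F)(F)F
F3 | step 9 | ethyl (2E)-3,7-dimethyl-2-(3-methylbut-2-en-1-yl)octa-2,6-dienoate | CCOC(=O)/C(CC=C(C)C)=C(\C)CCC=C(C)C
F4 | step 9 | (2E)-3,7-dimethyl-2-(3-methylbut-2-en-1-yl)octa-2,6-dien-1-ol | OC/C(CC=C(C)C)=C(\C)CCC=C(C)C
F5 | step 9 | 3-[4-{[(2E)-3,7-dimethyl-2-(3-methylbut-2-en-1-yl)octa-2,6-dien-1-yl]oxy}-2,6-dihydroxy-3,5-bis(3-methylbut-2-en-1-yl)benzoyl]phenyl 4-methylbenzenesulfonate | Cc1ccc(cc1)S(=O)(=O)Oc1cccc(c1)C(=O)c1c(O)c(CC=C(C)C)c(OC/C(CC=C(C)C)=C(\C)CCC=C(C)C)c(CC=C(C)C)c1O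
F0 | step 11 | none | none
F6 | step 8 | (2Z)-1-bromo-3,7-dimethyl-2-(3-methylbut-2-en-1-yl)octa-2,6-diene | BrC/C(CC=C(C)C)=C(/C)CCC=C(C)C
A1 | alternative 1 | bicyclic enol lactone: ring B with C5=C9 double bond, lactone oxygen on C9, acyl carbon C4, methoxy on C2 | CC(C)=CCC[C@@]1(C)[C@@H](CC=C(C)C)CC(CC=C(C)C)=C2OC(=O)C=C(OC)[C@@]12CC=C(C)C
A2 | alternative 1 | bicyclic methyl enol ether of the 2,4,9-trione without aroyl group | CC(C)=CCC[C@@]1(C)[C@@H](CC=C(C)C)C[C@]2(CC=C(C)C)C(=O)[C@@]1(CC=C(C)C)C(OC)=CC2=O
A3 | alternative 2 | tert-butyldimethylsilyl enol ether (C9=C1) of the cyclohexanone carrying a propynoyl group on C5 | CC(C)=CCC[C@@]1(C)[C@@H](CC=C(C)C)C[C@@](CC=C(C)C)(C(=O)C#C)C(O[Si](C)(C)C(C)(C)C)=C1CC=C(C)C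
A4 | alternative 2 | bicyclo[3.3.1]non-2-ene-4,9-dione with the ring B substituents of the target | CC(C)=CCC[C@@]1(C)[C@@H](CC=C(C)C)C[C@]2(CC=C(C)C)C(=O)[C@@]1(CC=C(C)C)C=CC2=O
A5 | alternative 3 | [3-(methoxymethoxy)phenyl][2,4,6-trihydroxy-3,5-bis(3-methylbut-2-en-1-yl)phenyl]methanone | COCOc1cccc(c1)C(=O)c1c(O)c(CC=C(C)C)c(O)c(CC=C(C)C)c1O
A6 | alternative 3 | (2E)-2-(bromomethyl)-3,7-dimethylocta-2,6-dienal | O=C/C(CBr)=C(/C)CCC=C(C)C
A7 | alternative 3 | bicyclic trione with formyl on C7 and methoxymethyl-protected aroyl group | CC(C)=CCC[C@@]1(C)[C@@H](C=O)C[C@]2(CC=C(C)C)C(=O)[C@@]1(CC=C(C)C)C(=O)C(C(=O)c1cccc(OCOC)c1)=C2O
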